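The all-trans cyclobutane is cut at the two ring bonds that join C1, an acyl-bearing carbon, to the benzylic carbons C2 and C4. C1 becomes the carbon of dimethyl malonate; C2–C3–C4 becomes a meso syn,syn-1,3-diol, activated as its all-cis six-membered cyclic sulfate, in which C3 carries a benzyloxymethyl group as a latent carboxyl. One operation, a double SN2 alkylation, forms both bonds, closes the four-membered ring and, by two inversions, fixes the phenyl groups cis. The diol comes from a syn aldol and a syn reduction. Afterwards both carboxyl-bearing carbons are brought to the stable trans arrangement and the two acids acylate resorcinol.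

Key step: step 5

Remark: the target is achiral (mirror plane through C1 and C3), so chiral intermediates are racemic and drawn as one enantiomer; cyclobutane numbering is C1 (malonate-derived), C2 and C4 (phenyl-bearing), C3 (benzyloxymethyl-bearing).

Step 1
Reactants: 1 trimethyl[(1-phenylethenyl)oxy]silane; 2 benzyl chloromethyl ether
Product: 3 3-(benzyloxy)-1-phenylpropan-1-one
Conditions: ZnBr2 (10 mol %), CH2Cl2, 0 °C to rt
Reagents that add atoms: none
Why: Lewis-acid-promoted (Mukaiyama-type) alkylation of a silyl enol ether by the oxocarbenium ion of an α-chloro ether puts the benzyloxymethyl group on carbon only and once only, which a free enolate would not guarantee; no stereocenter is formed.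

Step 2
Reactants: 3 3-(benzyloxy)-1-phenylpropan-1-one; 4 benzaldehyde
Product: 7 rac-(2R,3R)-2-[(benzyloxy)methyl]-3-hydroxy-1,3-diphenylpropan-1-one (syn aldol), via Z dibutylboron enolate 5 (not isolated), via dibutylboron aldolate 6 (not isolated)
Conditions: Bu2BOTf, iPr2NEt, CH2Cl2, −78 °C; 4, −78 to 0 °C; then pH 7 buffer, MeOH, 30% H2O2, 0 °C
Reagents that add atoms: none
Why: Boron-mediated aldol addition, in which soft enolisation of the aryl ketone gives the Z enolate that adds to benzaldehyde through a closed chair transition state with the aldehyde phenyl equatorial, so that C2 and C3 are set syn, while the covalent B–O bond and low temperature should suppress β-elimination of benzyl oxide.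

Step 3
Reactants: 7 rac-(2R,3R)-2-[(benzyloxy)methyl]-3-hydroxy-1,3-diphenylpropan-1-one
Product: 9 (1R,2s,3S)-2-[(benzyloxy)methyl]-1,3-diphenylpropane-1,3-diol (meso syn,syn diol), via diethylboron chelate 8 (not isolated)
Conditions: Et2BOMe, THF/MeOH (4:1), −78 °C; NaBH4, −78 °C; then MeOH co-evaporation (releases the diol and returns Et2BOMe)
Reagents that add atoms: none
Why: Narasaka–Prasad reduction, in which the boron chelate of the β-hydroxy ketone adopts a half-chair and external hydride adds axially, anti to the pseudoaxial benzyloxymethyl group, so the new carbinol is 1,3-syn to the existing one and the meso syn,syn diol should result.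

Step 4
Reactants: 9 (1R,2s,3S)-2-[(benzyloxy)methyl]-1,3-diphenylpropane-1,3-diol
Product: 11 (4R,5s,6S)-5-[(benzyloxy)methyl]-4,6-diphenyl-1,3,2-dioxathiane 2,2-dioxide (all-cis cyclic sulfate), via cyclic sulfite 10 (not isolated)
Conditions: SOCl2, Et3N, CH2Cl2, 0 °C; then RuCl3·xH2O (cat.), NaIO4, MeCN/CH2Cl2/H2O, 0 °C, short reaction time
Reagents that add atoms: thionyl chloride, O=S(Cl)Cl; sodium periodate, [Na+].[O-][I](=O)(=O)=O
Why: Standard two-stage cyclic sulfate synthesis (cyclic sulfite formation, then RuO4-catalysed oxidation at sulfur) that touches no carbon stereocenter, so the syn,syn diol gives the all-cis ring, and the brief cold oxidation should spare the benzyl ether and the phenyl rings.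

Step 5
Reactants: 11 (4R,5s,6S)-5-[(benzyloxy)methyl]-4,6-diphenyl-1,3,2-dioxathiane 2,2-dioxide; 12 dimethyl malonate
Product: 15 dimethyl (2R,3r,4S)-3-[(benzyloxy)methyl]-2,4-diphenylcyclobutane-1,1-dicarboxylate (phenyls cis; benzyloxymethyl trans to both), via sodium dimethyl malonate 13 (not isolated), via ring-opened sulfate monoester 14 (not isolated)
Conditions: NaH (2.2 equiv), DME, 0 °C to rt, then 80 °C
Reagents that add atoms: none
Why: Sodium dimethyl malonate opens the cyclic sulfate by SN2 attack at one benzylic carbon (inversion), and after a second deprotonation the substituted malonate anion displaces the sulfate monoester at the other benzylic carbon (second inversion). The closest known reaction type is the double alkylation of malonate by cyclic sulfates or disulfonates of diols, which delivers cycloalkane-1,1-dicarboxylates. The cyclobutane closes in the 4-exo-tet mode. C2 and C4 are set by the stereospecific inversions at the two carbinol carbons of the meso diol, so both phenyls end up cis to each other and, because the sulfate is all-cis, trans to the untouched C3 substituent. The step needs substitution to beat E2 toward C3–H and ionisation of the benzylic sulfate, which the weakly basic soft carbanion, the unactivated C3–H (an ether and not a carbonyl on the side chain) and an aprotic ether solvent favour. C- rather than O-alkylation is expected because the oxygen terminus would have to close a six-membered ketene acetal, and the all-cis sulfate avoids building three contiguous cis substituents in the ring.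

Step 6
Reactants: 15 dimethyl (2R,3r,4S)-3-[(benzyloxy)methyl]-2,4-diphenylcyclobutane-1,1-dicarboxylate
Product: 16 methyl 3-[(benzyloxy)methyl]-2,4-diphenylcyclobutane-1-carboxylate (ring carbons C2 to C4 as in 15; mixture of C1 epimers)
Conditions: LiCl, H2O, DMSO, 155 °C
Reagents that add atoms: none
Why: Krapcho dealkoxycarbonylation, in which chloride attacks an unhindered ester methyl, CO2 is lost and the ester enolate is protonated, removes one ester without touching the benzylic ring carbons; the configuration at C1 is left open here and fixed in step 7.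

Step 7
Reactants: 16 methyl 3-[(benzyloxy)methyl]-2,4-diphenylcyclobutane-1-carboxylate (C1 epimers)
Product: 18 (1α,2β,3α,4β)-3-[(benzyloxy)methyl]-2,4-diphenylcyclobutane-1-carboxylic acid (all-trans), via all-trans methyl ester 17 (not isolated)
Conditions: NaOMe, MeOH, 65 °C; then H2O, 65 °C; then aq. HCl
Reagents that add atoms: water, O
Why: Base-mediated ester epimerisation through the enolate followed by saponification in the same pot, in which C1 is set under thermodynamic control with the carboxyl on the face opposite the two phenyls, and no ring-opening pathway exists because C3 does not yet carry a carbonyl.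

Step 8
Reactants: 18 (1α,2β,3α,4β)-3-[(benzyloxy)methyl]-2,4-diphenylcyclobutane-1-carboxylic acid
Product: 19 (1α,2β,3α,4β)-3-(hydroxymethyl)-2,4-diphenylcyclobutane-1-carboxylic acid
Conditions: H2 (1 atm), Pd/C (10 wt %), EtOAc/MeOH, rt
Reagents that add atoms: none
Why: Catalytic hydrogenolysis of the benzyl ether, under which the cyclobutane C–C bonds and the acid are inert and no stereocenter changes.

Step 9
Reactants: 19 (1α,2β,3α,4β)-3-(hydroxymethyl)-2,4-diphenylcyclobutane-1-carboxylic acid
Product: 21 (1α,2β,3α,4β)-2,4-diphenylcyclobutane-1,3-dicarboxylic acid (all-trans diacid), via formyl acid 20 (not isolated)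
Conditions: TEMPO (20 mol %), PhI(OAc)2 (2.5 equiv), MeCN/H2O (1:1), rt
Reagents that add atoms: water, O
Why: Oxoammonium (TEMPO) oxidation with PhI(OAc)2 as terminal oxidant takes the primary alcohol through the aldehyde hydrate to the acid, and since the C3 substituent is already trans to both phenyls, enolisation of the aldehyde cannot erode it.

Step 10
Reactants: 21 (1α,2β,3α,4β)-2,4-diphenylcyclobutane-1,3-dicarboxylic acid; 22 resorcinol
Product: 24 [(1α,2β,3α,4β)-2,4-diphenylcyclobutane-1,3-diyl]bis[(2,4-dihydroxyphenyl)methanone] (target), via mono-acylated keto acid 23 (not isolated)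
Conditions: 22 (3 equiv), BF3·OEt2 (neat), 85 °C; then aq. NaOAc, 60 °C
Reagents that add atoms: none
Why: Friedel–Crafts (Nencki-type) C-acylation of resorcinol by the free acids in BF3·OEt2, directed to C4 of resorcinol (para to one hydroxyl, ortho to the other) and held as the BF2 chelate of the ortho-hydroxy ketone until work-up, while C1 and C3 can only equilibrate toward the all-trans arrangement of the target.

Compound list
1 | trimethyl[(1-phenylethenyl)oxy]silane | C=C(O[Si](C)(C)C)c1ccccc1 | starting material
2 | benzyl chloromethyl ether | ClCOCc1ccccc1 | starting material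
3 | 3-(benzyloxy)-1-phenylpropan-1-one | O=C(CCOCc1ccccc1)c1ccccc1 | intermediate
4 | benzaldehyde | O=Cc1ccccc1 | starting material
5 | (Z)-{[3-(benzyloxy)-1-phenylprop-1-en-1-yl]oxy}dibutylborane | CCCCB(CCCC)O/C(c1ccccc1)=C\COCc1ccccc1 | intermediate (not isolated)
6 | O-dibutylboryl derivative of syn aldol 7 (racemic) | CCCCB(CCCC)O[C@@H](c1ccccc1)[C@@H](COCc1ccccc1)C(=O)c1ccccc1 | intermediate (not isolated)
7 | rac-(2R,3R)-2-[(benzyloxy)methyl]-3-hydroxy-1,3-diphenylpropan-1-one (syn) | O[C@@H](c1ccccc1)[C@@H](COCc1ccccc1)C(=O)c1ccccc1 | intermediate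
8 | O-diethylboryl chelate of 7 (racemic) | CCB(CC)O[C@@H](c1ccccc1)[C@@H](COCc1ccccc1)C(=O)c1ccccc1 | intermediate (not isolated)
9 | (1R,2s,3S)-2-[(benzyloxy)methyl]-1,3-diphenylpropane-1,3-diol (meso; both hydroxyls syn to the benzyloxymethyl group) | O[C@@H](c1ccccc1)[C@@H](COCc1ccccc1)[C@@H](c1ccccc1)O | intermediate
10 | (4R,5s,6S)-5-[(benzyloxy)methyl]-4,6-diphenyl-1,3,2-dioxathiane 2-oxide (all-cis at carbon; epimers at sulfur) | O=S1O[C@@H](c2ccccc2)[C@@H](COCc2ccccc2)[C@@H](c2ccccc2)O1 | intermediate (not isolated)
11 | (4R,5s,6S)-5-[(benzyloxy)methyl]-4,6-diphenyl-1,3,2-dioxathiane 2,2-dioxide (all-cis) | O=S1(=O)O[C@@H](c2ccccc2)[C@@H](COCc2ccccc2)[C@@H](c2ccccc2)O1 | intermediate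
12 | dimethyl malonate | COC(=O)CC(=O)OC | starting material
13 | sodium dimethyl malonate | [Na+].COC(=O)[CH-]C(=O)OC | intermediate (not isolated)
14 | sodium salt of dimethyl 2-[2-(benzyloxymethyl)-1,3-diphenyl-3-(sulfooxy)propyl]malonate (racemic; first benzylic carbon inverted) | [Na+].COC(=O)C(C(=O)OC)[C@H](c1ccccc1)[C@@H](COCc1ccccc1)[C@@H](c1ccccc1)OS(=O)(=O)[O-] | intermediate (not isolated)
15 | dimethyl (2R,3r,4S)-3-[(benzyloxy)methyl]-2,4-diphenylcyclobutane-1,1-dicarboxylate (phenyls cis; benzyloxymethyl trans to both) | COC(=O)C1(C(=O)OC)[C@H](c2ccccc2)[C@@H](COCc2ccccc2)[C@@H]1c1ccccc1 | intermediate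
16 | methyl 3-[(benzyloxy)methyl]-2,4-diphenylcyclobutane-1-carboxylate (C2 to C4 as in 15; C1 epimers) | COC(=O)C1[C@H](c2ccccc2)[C@@H](COCc2ccccc2)[C@@H]1c1ccccc1 | intermediate
17 | methyl (1α,2β,3α,4β)-3-[(benzyloxy)methyl]-2,4-diphenylcyclobutane-1-carboxylate | COC(=O)[C@H]1[C@H](c2ccccc2)[C@@H](COCc2ccccc2)[C@@H]1c1ccccc1 | intermediate (not isolated)
18 | (1α,2β,3α,4β)-3-[(benzyloxy)methyl]-2,4-diphenylcyclobutane-1-carboxylic acid | OC(=O)[C@H]1[C@H](c2ccccc2)[C@@H](COCc2ccccc2)[C@@H]1c1ccccc1 | intermediate
19 | (1α,2β,3α,4β)-3-(hydroxymethyl)-2,4-diphenylcyclobutane-1-carboxylic acid | OC(=O)[C@H]1[C@H](c2ccccc2)[C@@H](CO)[C@@H]1c1ccccc1 | intermediate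
20 | (1α,2β,3α,4β)-3-formyl-2,4-diphenylcyclobutane-1-carboxylic acid | OC(=O)[C@H]1[C@H](c2ccccc2)[C@@H](C=O)[C@@H]1c1ccccc1 | intermediate (not isolated)
21 | (1α,2β,3α,4β)-2,4-diphenylcyclobutane-1,3-dicarboxylic acid | OC(=O)[C@H]1[C@H](c2ccccc2)[C@@H](C(=O)O)[C@@H]1c1ccccc1 | intermediate
22 | resorcinol | Oc1cccc(O)c1 | starting material
23 | (1α,2β,3α,4β)-3-(2,4-dihydroxybenzoyl)-2,4-diphenylcyclobutane-1-carboxylic acid | OC(=O)[C@H]1[C@H](c2ccccc2)[C@@H](C(=O)c2ccc(O)cc2O)[C@@H]1c1ccccc1 | intermediate (not isolated)
24 | [(1α,2β,3α,4β)-2,4-diphenylcyclobutane-1,3-diyl]bis[(2,4-dihydroxyphenyl)methanone] | O=C(c1ccc(O)cc1O)[C@H]1[C@H](c2ccccc2)[C@@H](C(=O)c2ccc(O)cc2O)[C@@H]1c1ccccc1 | target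

Total step count: 10
Longest linear sequence: 10 steps (from 1 and 2 to 24)

Steps most likely to fail

Step 5. After the first displacement, the ring-forming displacement of an anionic sulfate group at a hindered benzylic carbon may be outrun by elimination across C3–C4. Ionisation of the benzylic C–O bond could also occur, with loss of stereochemical integrity or O-alkylation. The fallback separates the two bond formations and exchanges the anionic leaving group for a neutral one. It sets out from cyclic sulfate 11, which is opened at room temperature by sodium dimethyl malonate 13 (one equivalent of NaH, THF) to the sulfate monoester 14. Mild acid hydrolysis (catalytic H2SO4, 1–2 equiv H2O, THF, 0 °C to rt) should give dimethyl 2-[2-(benzyloxymethyl)-3-hydroxy-1,3-diphenylpropyl]malonate F1, handled cold to forestall lactonisation. Sulfonylation with retention (Ms2O, Et3N, CH2Cl2, −30 °C) should give dimethyl 2-[2-(benzyloxymethyl)-3-(methylsulfonyloxy)-1,3-diphenylpropyl]malonate F2. This is cyclised cold (NaH, THF, 0 °C) by intramolecular malonate alkylation with inversion, and the fallback returns to the route at 15.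

Step 4. The doubly benzylic cyclic sulfate may decompose by hydrolysis or ionisation during the aqueous oxidation or on storage, and RuO4 may attack the benzyl ether. The fallback avoids both the cyclic sulfate and the oxidation. It sets out from diol 9, which is converted at −30 °C (Ms2O, Et3N, CH2Cl2) into (1R,2s,3S)-2-[(benzyloxy)methyl]-1,3-diphenylpropane-1,3-diyl dimethanesulfonate F3. This is used crude and cold in the classical malonate/1,3-disulfonate cyclobutane synthesis with sodium dimethyl malonate 13 and a second equivalent of NaH (THF/DMF, 0 °C to rt). Both sulfonates are displaced with inversion, so the fallback returns to the route at 15.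

Step 10. The hot Lewis acid may cleave the aryl-substituted cyclobutane through the enolised ketone (retro-Michael-type ring opening), or the reaction may stop at O-acylation or mono-acylation. The fallback replaces electrophilic aromatic substitution by addition of an aryl nucleophile. It sets out from diacid 21, which is coupled with N,O-dimethylhydroxylamine hydrochloride (EDC·HCl, HOBt, iPr2NEt, CH2Cl2) to (1α,2β,3α,4β)-N1,N3-dimethoxy-N1,N3-dimethyl-2,4-diphenylcyclobutane-1,3-dicarboxamide F4. Commercial 2,4-dimethoxyphenylmagnesium bromide (THF, 0 °C) should give [(1α,2β,3α,4β)-2,4-diphenylcyclobutane-1,3-diyl]bis[(2,4-dimethoxyphenyl)methanone] F5. BBr3 (CH2Cl2, −78 °C to rt) then cleaves the four methyl ethers, and the fallback returns to the route at target 24.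

Further compounds
F1 | step 5 | dimethyl 2-[2-(benzyloxymethyl)-3-hydroxy-1,3-diphenylpropyl]malonate (racemic; configuration as in 14) | COC(=O)C(C(=O)OC)[C@H](c1ccccc1)[C@@H](COCc1ccccc1)[C@@H](c1ccccc1)O
F2 | step 5 | dimethyl 2-[2-(benzyloxymethyl)-3-(methylsulfonyloxy)-1,3-diphenylpropyl]malonate (racemic; configuration as in 14) | COC(=O)C(C(=O)OC)[C@H](c1ccccc1)[C@@H](COCc1ccccc1)[C@@H](c1ccccc1)OS(C)(=O)=O
F3 | step 4 | (1R,2s,3S)-2-[(benzyloxy)methyl]-1,3-diphenylpropane-1,3-diyl dimethanesulfonate | CS(=O)(=O)O[C@@H](c1ccccc1)[C@@H](COCc1ccccc1)[C@@H](c1ccccc1)OS(C)(=O)=O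
F4 | step 10 | (1α,2β,3α,4β)-N1,N3-dimethoxy-N1,N3-dimethyl-2,4-diphenylcyclobutane-1,3-dicarboxamide | CON(C)C(=O)[C@H]1[C@H](c2ccccc2)[C@@H](C(=O)N(C)OC)[C@@H]1c1ccccc1
F5 | step 10 | [(1α,2β,3α,4β)-2,4-diphenylcyclobutane-1,3-diyl]bis[(2,4-dimethoxyphenyl)methanone] | COc1ccc(C(=O)[C@H]2[C@H](c3ccccc3)[C@@H](C(=O)c3ccc(OC)cc3OC)[C@@H]2c2ccccc2)c(OC)c1
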